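**Strategy.** The target is cut at C10–C1 and C4–C5 of its hydroazulene core (C1 quaternary CMe, C2/C3 CH2, C4 ester carbon, C5 ring-fusion CH, C6 carbinol, C7 CH2, C8/C9 epoxide, C10 CH2). Without these two bonds the fifteen core carbons are one head-to-tail farnesyl chain, so a daucene-forming terpene cyclase can close the seven-membered and the five-membered ring and set the quaternary C1 in a single operation. Its substrate is acyclic, achiral (2E,6E)-farnesyl diphosphate, made from farnesol in two steps. The two olefins of the product (C4=C5, C8=C9) then guide all oxygenation and the late attachment of the benzyl-protected vanilloyl group.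

Key step: step 3

**Remarks**
- Descriptors: daucane numbering as above; β is the face of the C1 methyl. The target is (1R,4R,5S,6S,8R,9S): 4β-acyloxy, 5α-H, 6α-OH, 8α,9α-epoxide.
- Assumption: a recombinant daucene-forming cyclase of the (1R) series is available; the sense of C1 is to be checked on the first batch of 5 (chiral GC, optical rotation).
- Precursor design: 3 is used as its tris-ammonium salt, free of chloride and inorganic diphosphate, and fed in portions under a hydrocarbon overlay. The cyclase itself isomerises the 2E olefin, so the chain needs no other change.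
- The C4 hydroxyl is tertiary and the C6 hydroxyl secondary, so the ester is made with C6 masked, and every later step avoids base to prevent a 1,3-acyl shift.

**Route**

Step 1
Reactants: 1 (2E,6E)-farnesol
Product: 2 (2E,6E)-farnesyl chloride
Conditions: NCS, Me2S, CH2Cl2, −40 °C; then 1, −40 to 0 °C
Reagents that add atoms: N-chlorosuccinimide, O=C1CCC(=O)N1Cl
Why: Corey–Kim chlorination converts the primary allylic alcohol through its alkoxysulfonium salt by direct SN2 displacement, so neither the olefin geometries nor the allylic position is disturbed.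

Step 2
Reactants: 2 (2E,6E)-farnesyl chloride
Product: 3 (2E,6E)-farnesyl diphosphate (handled as tris-ammonium salt)
Conditions: (Bu4N)3HP2O7, MeCN, rt; then cation-exchange resin (NH4+ form), aqueous NH4HCO3, lyophilisation
Reagents that add atoms: tris(tetrabutylammonium) hydrogen diphosphate, CCCC[N+](CCCC)(CCCC)CCCC.CCCC[N+](CCCC)(CCCC)CCCC.CCCC[N+](CCCC)(CCCC)CCCC.OP(=O)([O-])OP(=O)([O-])[O-]
Why: SN2 displacement of the primary allylic chloride by the diphosphate anion in acetonitrile, the standard route to allylic diphosphates, keeps both olefin geometries, and cation exchange gives the water-soluble salt the enzyme accepts.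

Step 3
Reactants: 3 (2E,6E)-farnesyl diphosphate
Product: 5 (1R)-dauca-4,8-diene (daucene), via nerolidyl diphosphate 4 (not isolated)
Conditions: recombinant daucene synthase (purified), MgCl2 (10 mM), HEPES buffer pH 7.5, dithiothreitol, glycerol (10%), 30 °C, pentane overlay
Reagents that add atoms: none
Why: Magnesium-assisted ionisation and return of the diphosphate at C8 (4) frees rotation so that C8=C9 can become the cis ring olefin; re-ionisation gives the allyl cation whose C10 terminus is attacked by C1 of the C1=C5 olefin while the C4=C11 olefin traps C5, and a 1,2-hydride shift from C4 to C11 followed by loss of H-5 leaves the tetrasubstituted C4=C5 olefin. The closest known reaction type is the ionisation-initiated cyclisation cascade of sesquiterpene synthases of the daucene and carotol family. The seven-membered ring closes in the 7-endo-trig mode (both carbons of the attacking C1=C5 olefin end up in the ring) and the five-membered ring in the 5-exo-trig mode (C11 stays outside). C1, the only stereocentre formed, is set by the active-site fold, which presents one face of the C1=C5 olefin to C10. The step needs 1,7-closure in preference to 1,6-, 1,10- or 1,11-closure and termination by deprotonation at C5 instead of water capture; the enzyme contour enforces both, and the substrate helps because the anti-Markovnikov first closure is viable only when the 1,5-diene spacing lets the terminal trisubstituted olefin intercept C5 at once to give a tertiary cation.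

Step 4
Reactants: 5 (1R)-dauca-4,8-diene
Product: 7 (1R)-dauca-5,8-dien-4-ol (both C4 epimers), via allylic hydroperoxide 6 (not isolated)
Conditions: O2, tetraphenylporphyrin (cat.), white LED, CH2Cl2, −20 °C, stopped at about one equivalent of O2; then PPh3, −20 °C to rt
Reagents that add atoms: dioxygen, O=O
Why: In the Schenck ene reaction singlet oxygen should attack the tetrasubstituted C4=C5 olefin faster than the trisubstituted C8=C9 olefin, bond to the less encumbered C4 and take H-6, the only allylic hydrogen on the C5 side (C1 is quaternary); the C4 configuration does not matter because C4 becomes sp2 again in step 5.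

Step 5
Reactants: 7 (1R)-dauca-5,8-dien-4-ol
Product: 8 (1R)-dauca-4,8-dien-6-one
Conditions: pyridinium chlorochromate [C5H5NH][CrO3Cl], NaOAc, 4 Å molecular sieves, CH2Cl2, rt
Reagents that add atoms: none
Why: In the Babler–Dauben oxidative transposition the tertiary allylic chromate ester shifts [3,3] to the secondary C6 chromate, which is oxidised to the enone, so both C4 epimers converge, and acetate buffering should keep the C8=C9 olefin out of conjugation.

Step 6
Reactants: 8 (1R)-dauca-4,8-dien-6-one
Product: 9 (1R,6R)-dauca-4,8-dien-6-ol (6β-OH)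
Conditions: NaBH4, CeCl3·7H2O, MeOH, −78 °C
Reagents that add atoms: none
Why: Luche reduction gives clean 1,2-addition, and hydride is expected to enter C6 from the α face, anti to the C1 methyl that stands 1,3 to the carbonyl (the usual course for cyclic ketones with a 1,3-related axial methyl), which sets the 6β-alcohol.

Step 7
Reactants: 9 (1R,6R)-dauca-4,8-dien-6-ol
Product: 10 (1R,4R,5S,6R)-4,5-epoxydauc-8-en-6-ol
Conditions: VO(acac)2 (5 mol%), t-BuOOH (1.2 equiv, decane), CH2Cl2, 0 °C
Reagents that add atoms: tert-butyl hydroperoxide, CC(C)(C)OO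
Why: In this hydroxyl-directed vanadium epoxidation the vanadate ester of the 6β-hydroxyl delivers oxygen to the same (β) face of the allylic C4=C5 olefin, setting C4 and C5, and the allylic olefin should react well before the homoallylic C8=C9 olefin at one equivalent of oxidant.

Step 8
Reactants: 10 (1R,4R,5S,6R)-4,5-epoxydauc-8-en-6-ol
Product: 13 (1R,4R,5R)-4-hydroxydauc-8-en-6-one (4β-OH; 5α-H), via epoxy silyl ether 11 (not isolated), via siloxy ketone 12 (not isolated)
Conditions: TMSOTf (1.5 equiv), i-Pr2NEt (2 equiv), CH2Cl2, −78 °C; then aqueous citric acid, THF, 0 °C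
Reagents that add atoms: none
Why: In this semipinacol (non-aldol aldol) rearrangement of a 2,3-epoxy alcohol silyl ether, silyl activation opens the epoxide at C5 while H-6, anti-periplanar to the breaking C5–O bond, migrates to the α face of C5 with inversion, so the 6β-carbinol configuration is relayed into the trans ring fusion (5α-H), the β C4–O bond is untouched and C6 becomes the ketone; mild acid then cleaves the tertiary silyl ether.

Step 9
Reactants: 13 (1R,4R,5R)-4-hydroxydauc-8-en-6-one
Product: 14 (1R,4R,5S,6S)-dauc-8-ene-4,6-diol (4β-OH; 6α-OH)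
Conditions: Me4NBH(OAc)3, MeCN/AcOH (1:1), −30 °C
Reagents that add atoms: none
Why: In the Evans–Saksena reduction the 4β-hydroxyl exchanges onto boron and delivers hydride through a six-membered transition state to the β face of the C6 ketone, giving the 6α-alcohol (1,3-anti diol) against the intrinsic α-face preference, and the acidic medium avoids enolisation toward C7.

Step 10
Reactants: 14 (1R,4R,5S,6S)-dauc-8-ene-4,6-diol
Product: 15 (1R,4R,5S,6S)-6-(4-methoxybenzyloxy)dauc-8-en-4-ol
Conditions: NaH (1.1 equiv), 4-methoxybenzyl chloride, Bu4NI (cat.), THF/DMF (4:1), 0 °C to rt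
Reagents that add atoms: 4-methoxybenzyl chloride, COc1ccc(CCl)cc1
Why: Williamson etherification takes the secondary C6 alkoxide only, because the tertiary C4 hydroxyl between isopropyl and the ring fusion is too hindered, and a benzylic ether is chosen because, unlike a silyl ether, it cannot migrate to the C4 alkoxide in step 12.

Step 11
Reactants: 16 4-(benzyloxy)-3-methoxybenzoic acid
Product: 17 4-(benzyloxy)-3-methoxybenzoyl chloride
Conditions: (COCl)2, DMF (cat.), CH2Cl2, 0 °C to rt
Reagents that add atoms: oxalyl chloride, O=C(Cl)C(Cl)=O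
Why: Standard acid chloride formation through the catalytic chloroiminium species gives an aroyl chloride that has no α-hydrogen and so cannot form a ketene under the basic acylation that follows.

Step 12
Reactants: 15 (1R,4R,5S,6S)-6-(4-methoxybenzyloxy)dauc-8-en-4-ol; 17 4-(benzyloxy)-3-methoxybenzoyl chloride
Product: 19 (1R,4R,5S,6S)-6-(4-methoxybenzyloxy)dauc-8-en-4-yl 4-(benzyloxy)-3-methoxybenzoate, via potassium alkoxide 18 (not isolated)
Conditions: KN(SiMe3)2 (1.3 equiv), THF, −78 °C; then 17 (1.5 equiv), −78 to 0 °C
Reagents that add atoms: none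
Why: O-Acylation of a preformed tertiary potassium alkoxide by an aroyl chloride is the standard way to esterify hindered tertiary alcohols, and with C6 blocked the ester can form only at C4, with retention there.

Step 13
Reactants: 19 (1R,4R,5S,6S)-6-(4-methoxybenzyloxy)dauc-8-en-4-yl 4-(benzyloxy)-3-methoxybenzoate
Product: 20 (1R,4R,5S,6S)-6-hydroxydauc-8-en-4-yl 4-(benzyloxy)-3-methoxybenzoate
Conditions: DDQ (1.5 equiv), CH2Cl2/pH 7 phosphate buffer (10:1), 0 °C
Reagents that add atoms: none
Why: DDQ cleaves the 4-methoxybenzyl ether by hydride abstraction and hydrolysis of the oxocarbenium ion under neutral buffered conditions, which should prevent acyl migration to the freed secondary oxygen and spare the plain benzyl ether and the olefin.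

Step 14
Reactants: 20 (1R,4R,5S,6S)-6-hydroxydauc-8-en-4-yl 4-(benzyloxy)-3-methoxybenzoate
Product: 21 (1R,4R,5S,6S,8R,9S)-8,9-epoxy-6-hydroxydaucan-4-yl 4-(benzyloxy)-3-methoxybenzoate
Conditions: VO(acac)2 (10 mol%), t-BuOOH (2 equiv, decane), CH2Cl2, 0 °C to rt
Reagents that add atoms: tert-butyl hydroperoxide, CC(C)(C)OO
Why: In this vanadium epoxidation directed by a cyclic homoallylic alcohol the 6α-hydroxyl delivers oxygen to the α face of the C8=C9 olefin, setting C8 and C9 syn to the hydroxyl, while the masked phenol can neither bind vanadium nor be oxidised.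

Step 15
Reactants: 21 (1R,4R,5S,6S,8R,9S)-8,9-epoxy-6-hydroxydaucan-4-yl 4-(benzyloxy)-3-methoxybenzoate
Product: 22 (1R,4R,5S,6S,8R,9S)-8,9-epoxy-6-hydroxydaucan-4-yl 4-hydroxy-3-methoxybenzoate (CNP0315707.1)
Conditions: H2 (1 atm), Pd/C (10%), EtOAc, rt
Reagents that add atoms: none
Why: Hydrogenolysis of the aryl benzyl ether on palladium is neutral, so the trisubstituted epoxide, the tertiary ester and the free secondary alcohol should survive and no base is present to trigger acyl migration.

**Compound list**

1 | (2E,6E)-farnesol | CC(C)=CCC/C(C)=C/CC/C(C)=C/CO | starting material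
2 | (2E,6E)-farnesyl chloride | CC(C)=CCC/C(C)=C/CC/C(C)=C/CCl | intermediate
3 | (2E,6E)-farnesyl diphosphate (drawn as the free acid; handled as tris-ammonium salt) | CC(C)=CCC/C(C)=C/CC/C(C)=C/COP(=O)(O)OP(=O)(O)O | intermediate
4 | (6E)-nerolidyl diphosphate, enzyme-bound (C3 configuration fixed by the enzyme, not assigned) | C=CC(C)(CC/C=C(\C)CCC=C(C)C)OP(=O)(O)OP(=O)(O)O | intermediate (not isolated)
5 | (1R)-dauca-4,8-diene (daucene) | CC(C)C1=C2CCC(C)=CC[C@@]2(C)CC1 | intermediate
6 | (1R)-4-hydroperoxydauca-5,8-diene (both C4 epimers) | CC(C)C1(OO)CC[C@]2(C)CC=C(C)CC=C12 | intermediate (not isolated)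
7 | (1R)-dauca-5,8-dien-4-ol (both C4 epimers) | CC(C)C1(O)CC[C@]2(C)CC=C(C)CC=C12 | intermediate
8 | (1R)-dauca-4,8-dien-6-one | CC(C)C1=C2C(=O)CC(C)=CC[C@@]2(C)CC1 | intermediate
9 | (1R,6R)-dauca-4,8-dien-6-ol (6β-OH) | CC(C)C1=C2[C@H](O)CC(C)=CC[C@@]2(C)CC1 | intermediate
10 | (1R,4R,5S,6R)-4,5-epoxydauc-8-en-6-ol (4β,5β-epoxide; 6β-OH) | CC(C)[C@]12CC[C@]3(C)CC=C(C)C[C@@H](O)[C@]13O2 | intermediate
11 | (1R,4R,5S,6R)-4,5-epoxy-6-(trimethylsilyloxy)dauc-8-ene | CC(C)[C@]12CC[C@]3(C)CC=C(C)C[C@@H](O[Si](C)(C)C)[C@]13O2 | intermediate (not isolated)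
12 | (1R,4R,5R)-4-(trimethylsilyloxy)dauc-8-en-6-one | CC(C)[C@]1(O[Si](C)(C)C)CC[C@]2(C)CC=C(C)CC(=O)[C@@H]12 | intermediate (not isolated)
13 | (1R,4R,5R)-4-hydroxydauc-8-en-6-one (4β-OH; 5α-H) | CC(C)[C@]1(O)CC[C@]2(C)CC=C(C)CC(=O)[C@@H]12 | intermediate
14 | (1R,4R,5S,6S)-dauc-8-ene-4,6-diol (4β-OH; 6α-OH) | CC(C)[C@]1(O)CC[C@]2(C)CC=C(C)C[C@H](O)[C@@H]12 | intermediate
15 | (1R,4R,5S,6S)-6-(4-methoxybenzyloxy)dauc-8-en-4-ol | CC(C)[C@]1(O)CC[C@]2(C)CC=C(C)C[C@H](OCc3ccc(OC)cc3)[C@@H]12 | intermediate
16 | 4-(benzyloxy)-3-methoxybenzoic acid (O-benzylvanillic acid) | COc1cc(C(=O)O)ccc1OCc1ccccc1 | starting material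
17 | 4-(benzyloxy)-3-methoxybenzoyl chloride | COc1cc(C(=O)Cl)ccc1OCc1ccccc1 | intermediate
18 | potassium (1R,4R,5S,6S)-6-(4-methoxybenzyloxy)dauc-8-en-4-olate | CC(C)[C@]1([O-])CC[C@]2(C)CC=C(C)C[C@H](OCc3ccc(OC)cc3)[C@@H]12.[K+] | intermediate (not isolated)
19 | (1R,4R,5S,6S)-6-(4-methoxybenzyloxy)dauc-8-en-4-yl 4-(benzyloxy)-3-methoxybenzoate | COc1cc(C(=O)O[C@@]2(C(C)C)CC[C@]3(C)CC=C(C)C[C@H](OCc4ccc(OC)cc4)[C@H]32)ccc1OCc1ccccc1 | intermediate
20 | (1R,4R,5S,6S)-6-hydroxydauc-8-en-4-yl 4-(benzyloxy)-3-methoxybenzoate | COc1cc(C(=O)O[C@@]2(C(C)C)CC[C@]3(C)CC=C(C)C[C@H](O)[C@H]32)ccc1OCc1ccccc1 | intermediate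
21 | (1R,4R,5S,6S,8R,9S)-8,9-epoxy-6-hydroxydaucan-4-yl 4-(benzyloxy)-3-methoxybenzoate (8α,9α-epoxide) | COc1cc(C(=O)O[C@@]2(C(C)C)CC[C@]3(C)C[C@@H]4O[C@]4(C)C[C@H](O)[C@H]32)ccc1OCc1ccccc1 | intermediate
22 | (1R,4R,5S,6S,8R,9S)-8,9-epoxy-6-hydroxydaucan-4-yl 4-hydroxy-3-methoxybenzoate (CNP0315707.1) | COc1cc(C(=O)O[C@@]2(C(C)C)CC[C@]3(C)C[C@@H]4O[C@]4(C)C[C@H](O)[C@H]32)ccc1O | target

**Step count.** Total: 15 steps. Longest linear sequence: 14 steps (steps 1–10 and 12–15).

**Steps most likely to fail**

Step 3. The cyclase may end the cascade by water capture or by deprotonation at another carbon, or fold the chain in the mirror-image sense, so that daucene forms in low proportion or in the wrong enantiomeric series.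

Step 4. The ene reaction may lack site selectivity: oxygen may bond to C5 with hydrogen loss from C3 or C11, or the C8=C9 olefin may react, and the diene may be over-oxidised. Fallback, setting out from 5 and returning at 8: allylic hydroxylation with SeO2 (cat.) and t-BuOOH in CH2Cl2. Selenium should bond to the less hindered C4 in the ene step and return oxygen to C6 by [2,3]-shift, giving dauca-4,8-dien-6-ol F1 as a C6 epimer mixture. MnO2 in CH2Cl2 then oxidises F1 to enone 8.

Step 8. Ionisation may occur at C4–O with elimination, or C7 (ring contraction) or the C1 methyl may migrate in place of the hydride. Fallback, setting out from 10 and returning at 13: Dess–Martin periodinane (NaHCO3, CH2Cl2) oxidises 10 to the epoxy ketone F2. SmI2 in THF/MeOH at −78 °C then cleaves the C5–O bond reductively to ketol 13. In this variant C5 rests on protonation of the samarium enolate, which must favour the trans ring fusion.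

**Further compounds**

F1 | step 4 | (1R)-dauca-4,8-dien-6-ol (both C6 epimers) | CC(C)C1=C2C(O)CC(C)=CC[C@@]2(C)CC1
F2 | step 8 | (1R,4R,5R)-4,5-epoxydauc-8-en-6-one | CC(C)[C@]12CC[C@]3(C)CC=C(C)CC(=O)[C@]13O2
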